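**Retrosynthetic overview** (germacrane numbering: C1–C10 carbocycle, C11–C13 lactone carbons, C14 ester carbon, C15 methyl)
1. Last operations: cleavage of a C9 silyl ether, and attachment of the preformed (2S,3S)-epoxyangelic acid 4 at O8 by Mitsunobu inversion of an 8R alcohol.
2. Key disconnection C7–C8: the C8 carbinol is homoallylic to the exocyclic C11=C13 of the lactone through the ring-fusion carbon C7 (O–C8–C7–C11=C13). The ten-membered carbocycle can therefore be closed by intramolecular Nozaki–Hiyama allylation of a C8 aldehyde with a flat 3-(bromomethyl)butenolide (C13–Br, C7=C11), which also creates C7, C8 and the exo-methylene.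
3. The open chain comes from Wittig union at C10=C1 of ynal 9 (C1–C7, with the 4,5-oxirane from Sharpless epoxidation) with ylide 17 (C8–C10 and C14, C9 from (R)-glycidol), then zinc semi-reduction to the 2Z alkene and butenolide formation by RCM.
4. Ring order: side-chain oxirane (step 2), 4,5-oxirane (step 4), butenolide (step 16), ten-membered carbocycle (step 19). No ring is formed after step 19.

Key step: step 19

Abbreviations: TBS = tert-butyldimethylsilyl; PMB = 4-methoxybenzyl; DIPT = diisopropyl tartrate.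
Remark (assumption): the macrocyclic allylation is taken to follow the same closed, chair-like transition state as intermolecular allylations with γ-substituted allylmetals, so the C8 alcohol is expected as the 7,8-anti (8R) isomer and is inverted in step 20.
Remark: compounds 1, 5, 10 and 2-(bromomethyl)acrylic acid are taken as commercial.

**Route**

Step 1
Reactants: 1 angelic acid
Product: 2 (Z)-2-methylbut-2-en-1-ol
Conditions: LiAlH4, Et2O, 0 °C → rt; H2O/NaOH work-up
Reagents that add atoms: none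
Why: LiAlH4 reduction of the carboxylic acid should give the primary allylic alcohol with the Z alkene unchanged.

Step 2
Reactants: 2 (Z)-2-methylbut-2-en-1-ol
Product: 3 [(2R,3S)-2,3-dimethyloxiran-2-yl]methanol
Conditions: Ti(OiPr)4 (cat.), D-(−)-DIPT (cat.), t-BuOOH, 4 Å MS, CH2Cl2, −20 °C
Reagents that add atoms: tert-butyl hydroperoxide, CC(C)(C)OO
Why: Katsuki–Sharpless asymmetric epoxidation of a primary allylic alcohol; the D-(−)-tartrate complex should deliver oxygen to the face that sets C2 (R) and C3 (S), and the Z alkene fixes CH2OH cis to the C3 methyl.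

Step 3
Reactants: 3 [(2R,3S)-2,3-dimethyloxiran-2-yl]methanol
Product: 4 (2S,3S)-2,3-dimethyloxirane-2-carboxylic acid
Conditions: RuCl3 (cat.), NaIO4, CCl4/MeCN/H2O, rt
Reagents that add atoms: sodium periodate (terminal source of the new oxygen, passed on through RuO4/water), [Na+].[O-]I(=O)(=O)=O
Why: RuO4 oxidation (Sharpless conditions) of a primary epoxy alcohol to the glycidic acid, which does not touch the oxirane or its two stereocentres.

Step 4
Reactants: 5 (E)-3-methylpent-2-en-4-yn-1-ol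
Product: 6 [(2R,3R)-3-ethynyl-3-methyloxiran-2-yl]methanol
Conditions: Ti(OiPr)4 (cat.), D-(−)-DIPT (cat.), t-BuOOH, 4 Å MS, CH2Cl2, −20 °C
Reagents that add atoms: tert-butyl hydroperoxide, CC(C)(C)OO
Why: Katsuki–Sharpless asymmetric epoxidation of a geraniol-type trisubstituted allylic alcohol; D-(−)-tartrate should set C4 and C5 (both R), and the E alkene fixes the trans-oxirane.

Step 5
Reactants: 6 [(2R,3R)-3-ethynyl-3-methyloxiran-2-yl]methanol
Product: 7 (2S,3R)-3-ethynyl-3-methyloxirane-2-carbaldehyde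
Conditions: TEMPO (cat.), PhI(OAc)2, CH2Cl2, rt; used as a solution without concentration
Reagents that add atoms: none
Why: TEMPO/PhI(OAc)2 oxidation of a primary alcohol should stop at the aldehyde and leave the oxirane intact (the S descriptor at the former R centre is a priority change only).

Step 6
Reactants: 7 (2S,3R)-3-ethynyl-3-methyloxirane-2-carbaldehyde
Product: 8 (1S)-1-[(2R,3R)-3-ethynyl-3-methyloxiran-2-yl]prop-2-en-1-ol
Conditions: CH2=CHMgBr, MgBr2·OEt2, CH2Cl2/Et2O, −78 °C; aqueous work-up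
Reagents that add atoms: vinylmagnesium bromide, C=C[Mg]Br
Why: Chelation-controlled Grignard addition (Cram chelate of Mg between the aldehyde oxygen and the oxirane oxygen); vinyl should attack anti to the C4–C5 bond and give the threo (5,6-syn) alcohol, C6 = S.

Step 7
Reactants: 8 (1S)-1-[(2R,3R)-3-ethynyl-3-methyloxiran-2-yl]prop-2-en-1-ol
Product: 9 3-{(2R,3R)-3-[(1S)-1-hydroxyprop-2-en-1-yl]-2-methyloxiran-2-yl}prop-2-ynal
Conditions: n-BuLi (2.2 equiv), THF, −78 °C; DMF; AcOH quench at −78 °C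
Reagents that add atoms: N,N-dimethylformamide, CN(C)C=O
Why: Formylation of a lithium acetylide with DMF on the alkoxide/acetylide dianion; the hemiaminal should survive until the acidic quench, which releases the ynal without free amine or base.

Step 8
Reactants: 10 (R)-glycidol
Product: 11 (S)-2-{[(4-methoxybenzyl)oxy]methyl}oxirane
Conditions: NaH, PMBCl, Bu4NI (cat.), THF/DMF, 0 °C → rt
Reagents that add atoms: 4-methoxybenzyl chloride, COc1ccc(CCl)cc1
Why: Williamson etherification of the primary alkoxide; the stereocentre is not involved (the S descriptor is a priority change only).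

Step 9
Reactants: 11 (S)-2-{[(4-methoxybenzyl)oxy]methyl}oxirane
Product: 12 (R)-1-iodo-3-[(4-methoxybenzyl)oxy]propan-2-ol
Conditions: LiI, AcOH, THF, 0 °C → rt
Reagents that add atoms: lithium iodide, [Li+].[I-]
Why: Regioselective SN2 opening of the terminal oxirane carbon by iodide under mild acid, which leaves the carbinol stereocentre (later C9) untouched.

Step 10
Reactants: 12 (R)-1-iodo-3-[(4-methoxybenzyl)oxy]propan-2-ol
Product: 13 (R)-tert-butyl{[1-iodo-3-(4-methoxybenzyloxy)propan-2-yl]oxy}dimethylsilane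
Conditions: TBSCl, imidazole, DMF, rt
Reagents that add atoms: tert-butyldimethylsilyl chloride, CC(C)(C)[Si](C)(C)Cl
Why: Standard silylation of the secondary alcohol (Corey conditions); no stereocentre is touched.

Step 11
Reactants: 13 (R)-tert-butyl{[1-iodo-3-(4-methoxybenzyloxy)propan-2-yl]oxy}dimethylsilane
Product: 14 [(2R)-2-(TBSO)-3-(PMBO)propyl]triphenylphosphonium iodide
Conditions: PPh3, MeCN, 85 °C
Reagents that add atoms: triphenylphosphine, c1ccc(cc1)P(c1ccccc1)c1ccccc1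
Why: SN2 quaternization of triphenylphosphine by the primary iodide (phosphonium salt formation).

Step 12
Reactants: 14 [(2R)-2-(TBSO)-3-(PMBO)propyl]triphenylphosphonium iodide
Product: 17 methyl (3R)-3-(TBSO)-4-(PMBO)-2-(triphenylphosphoranylidene)butanoate, via phosphonium ylide 15 (not isolated), via acylphosphonium chloride 16 (not isolated)
Conditions: NaHMDS, THF, −78 °C; cannulation into ClCO2Me, −78 °C; then Et3N, 0 °C
Reagents that add atoms: methyl chloroformate, COC(=O)Cl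
Why: Bestmann-type C-acylation of a non-stabilized ylide by a chloroformate followed by deprotonation should give the ester-stabilized ylide; inverse addition at −78 °C suppresses transylidation and loss of the β-silyloxy group, and C9 is untouched.

Step 13
Reactants: 9 3-{(2R,3R)-3-[(1S)-1-hydroxyprop-2-en-1-yl]-2-methyloxiran-2-yl}prop-2-ynal; 17 methyl (3R)-3-(TBSO)-4-(PMBO)-2-(triphenylphosphoranylidene)butanoate
Product: 18 methyl (2E)-2-[(1S)-1-(TBSO)-2-(PMBO)ethyl]-5-{(2R,3R)-3-[(1S)-1-hydroxyprop-2-en-1-yl]-2-methyloxiran-2-yl}pent-2-en-4-ynoate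
Conditions: toluene, 50 °C
Reagents that add atoms: none
Why: Wittig olefination of a reactive ynal by an α-branched ester-stabilized ylide; the thermodynamically controlled oxaphosphetane should place the ester trans to the alkynyl group (2E), so that C9 and C2 are cis as the target requires.

Step 14
Reactants: 18 methyl (2E)-2-[(1S)-1-(TBSO)-2-(PMBO)ethyl]-5-{(2R,3R)-3-[(1S)-1-hydroxyprop-2-en-1-yl]-2-methyloxiran-2-yl}pent-2-en-4-ynoate
Product: 19 methyl (2E,4Z)-2-[(1S)-1-(TBSO)-2-(PMBO)ethyl]-5-{(2R,3R)-3-[(1S)-1-hydroxyprop-2-en-1-yl]-2-methyloxiran-2-yl}penta-2,4-dienoate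
Conditions: Zn(Cu/Ag), MeOH/H2O (1:1), 40 °C
Reagents that add atoms: none
Why: Boland reduction; activated zinc transfers electrons only to the conjugated alkyne and both hydrogens arrive cis, so the 4Z alkene should form while the isolated vinyl group, the oxirane and the esters remain.

Step 15
Reactants: 19 methyl (2E,4Z)-2-[(1S)-1-(TBSO)-2-(PMBO)ethyl]-5-{(2R,3R)-3-[(1S)-1-hydroxyprop-2-en-1-yl]-2-methyloxiran-2-yl}penta-2,4-dienoate
Product: 20 methyl (2E,4Z)-5-{(2R,3R)-3-[(1S)-1-{[2-(bromomethyl)prop-2-enoyl]oxy}prop-2-en-1-yl]-2-methyloxiran-2-yl}-2-[(1S)-1-(TBSO)-2-(PMBO)ethyl]penta-2,4-dienoate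
Conditions: 2-(bromomethyl)acrylic acid, DCC, DMAP (cat.), CH2Cl2, 0 °C
Reagents that add atoms: 2-(bromomethyl)acrylic acid, C=C(CBr)C(=O)O
Why: Steglich esterification of the secondary allylic alcohol with retention at C6; low temperature and a catalytic amount of DMAP limit attack on the allylic bromide.

Step 16
Reactants: 20 methyl (2E,4Z)-5-{(2R,3R)-3-[(1S)-1-{[2-(bromomethyl)prop-2-enoyl]oxy}prop-2-en-1-yl]-2-methyloxiran-2-yl}-2-[(1S)-1-(TBSO)-2-(PMBO)ethyl]penta-2,4-dienoate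
Product: 21 methyl (2E,4Z)-5-{(2R,3R)-3-[(2S)-4-(bromomethyl)-5-oxo-2,5-dihydrofuran-2-yl]-2-methyloxiran-2-yl}-2-[(1S)-1-(TBSO)-2-(PMBO)ethyl]penta-2,4-dienoate
Conditions: Grubbs II (cat.), 1,4-benzoquinone (cat.), CH2Cl2, 40 °C
Reagents that add atoms: none
Why: Ring-closing metathesis; the carbene loads on the monosubstituted vinyl group and closes onto the 1,1-disubstituted acrylate to the butenolide, and the diene cannot take part because the trans-oxirane would have to lie in a five- or six-membered ring.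

Step 17
Reactants: 21 methyl (2E,4Z)-5-{(2R,3R)-3-[(2S)-4-(bromomethyl)-5-oxo-2,5-dihydrofuran-2-yl]-2-methyloxiran-2-yl}-2-[(1S)-1-(TBSO)-2-(PMBO)ethyl]penta-2,4-dienoate
Product: 22 methyl (2E,4Z)-5-{(2R,3R)-3-[(2S)-4-(bromomethyl)-5-oxo-2,5-dihydrofuran-2-yl]-2-methyloxiran-2-yl}-2-[(1S)-1-(TBSO)-2-hydroxyethyl]penta-2,4-dienoate
Conditions: DDQ, CH2Cl2/pH 7 buffer, 0 °C
Reagents that add atoms: none
Why: Oxidative PMB cleavage by DDQ (benzylic hydride abstraction, then hydrolysis) under neutral, amine-free conditions that should spare the allylic bromide, the oxirane, the TBS ether and the electron-poor diene.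

Step 18
Reactants: 22 methyl (2E,4Z)-5-{(2R,3R)-3-[(2S)-4-(bromomethyl)-5-oxo-2,5-dihydrofuran-2-yl]-2-methyloxiran-2-yl}-2-[(1S)-1-(TBSO)-2-hydroxyethyl]penta-2,4-dienoate
Product: 23 methyl (2E,4Z)-5-{(2R,3R)-3-[(2S)-4-(bromomethyl)-5-oxo-2,5-dihydrofuran-2-yl]-2-methyloxiran-2-yl}-2-[(1S)-1-(TBSO)-2-oxoethyl]penta-2,4-dienoate
Conditions: Dess–Martin periodinane, NaHCO3, CH2Cl2, 0 °C → rt; used at once
Reagents that add atoms: none
Why: Dess–Martin oxidation under buffered, non-basic conditions should give the α-silyloxy aldehyde without epimerizing C9 or moving the C10=C1 double bond.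

Step 19
Reactants: 23 methyl (2E,4Z)-5-{(2R,3R)-3-[(2S)-4-(bromomethyl)-5-oxo-2,5-dihydrofuran-2-yl]-2-methyloxiran-2-yl}-2-[(1S)-1-(TBSO)-2-oxoethyl]penta-2,4-dienoate
Product: 25 methyl (4R,5R,6S,7R,8R,9S)-9-(TBSO)-4,5-epoxy-8-hydroxygermacra-1(10)E,2Z,11(13)-trien-6,12-olid-14-oate (8-epi alcohol), via allylchromium(III) dichloride 24 (not isolated)
Conditions: CrCl2 (8 equiv), THF, rt, slow addition of 23 to a final 2 mM; aqueous work-up
Reagents that add atoms: none
Why: CrCl2 reduces the allylic C–Br bond of 23 to the allylchromium(III) species 24, which adds through its γ-carbon C7 to the tethered C8 aldehyde in a six-membered chair transition state and moves the butenolide double bond C7=C11 to the exocyclic C11=C13 (Nozaki–Hiyama carbonyl allylation; closest known types are metal-mediated allylations of aldehydes with 3-(bromomethyl)furan-2(5H)-ones and macrocyclic closures of germacranolides with 2-(bromomethyl)acrylates). The ten-membered carbocycle is closed by the C7–C8 bond as a 10-exo-trig attack on the aldehyde, with the lactone and both oxiranes already in place. C7 is set by attack on the butenolide face anti to the C6–C5 bond, which gives the trans ring fusion as in intermolecular additions to 5-substituted butenolides. C8 is set by the chair transition state, in which the ring-locked E-type γ-substituent gives the 7,8-anti adduct, and Felkin–Anh attack anti to the C9 silyloxy group points the same way, so the 8R alcohol is expected. The step needs reduction of the allylic bromide in preference to the dienoate, the aldehyde and the vinyl oxirane, which the much faster reaction of Cr(II) with allylic halides in a neutral medium should secure. It also needs ring closure over oligomerization, which slow addition at high dilution and the U-shaped Z,Z-diene/trans-oxirane tether should secure.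

Step 20
Reactants: 25 methyl (4R,5R,6S,7R,8R,9S)-9-(TBSO)-4,5-epoxy-8-hydroxygermacra-1(10)E,2Z,11(13)-trien-6,12-olid-14-oate; 4 (2S,3S)-2,3-dimethyloxirane-2-carboxylic acid
Product: 26 methyl (4R,5R,6S,7S,8S,9S)-9-(TBSO)-8-{[(2S,3S)-2,3-dimethyloxirane-2-carbonyl]oxy}-4,5-epoxygermacra-1(10)E,2Z,11(13)-trien-6,12-olid-14-oate
Conditions: PPh3, DIAD (betaine preformed), toluene, 0 °C → rt
Reagents that add atoms: none
Why: Mitsunobu esterification; the C8 alcohol is activated as the alkoxyphosphonium ion and displaced by the carboxylate of 4 in an SN2 step, so 8R should become 8S, and preforming the betaine keeps free PPh3 away from the α-methylene lactone.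

Step 21
Reactants: 26 methyl (4R,5R,6S,7S,8S,9S)-9-(TBSO)-8-{[(2S,3S)-2,3-dimethyloxirane-2-carbonyl]oxy}-4,5-epoxygermacra-1(10)E,2Z,11(13)-trien-6,12-olid-14-oate
Product: 27 methyl (4R,5R,6S,7R,8S,9S)-8-{[(2S,3S)-2,3-dimethyloxirane-2-carbonyl]oxy}-4,5-epoxy-9-hydroxygermacra-1(10)E,2Z,11(13)-trien-6,12-olid-14-oate (CNP0131597.1)
Conditions: HF·pyridine, pyridine, THF, 0 °C → rt
Reagents that add atoms: none
Why: Fluoride-mediated cleavage of the secondary TBS ether under buffered, weakly acidic conditions should spare both oxiranes, the esters and the α-methylene lactone and avoid base-induced O8→O9 acyl shift.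

**Compound list**

1 | angelic acid, (Z)-2-methylbut-2-enoic acid | C/C=C(/C)C(=O)O | starting material
2 | (Z)-2-methylbut-2-en-1-ol | C/C=C(/C)CO | intermediate
3 | [(2R,3S)-2,3-dimethyloxiran-2-yl]methanol | OC[C@@]1(C)O[C@H]1C | intermediate
4 | (2S,3S)-2,3-dimethyloxirane-2-carboxylic acid | OC(=O)[C@@]1(C)O[C@H]1C | intermediate
5 | (E)-3-methylpent-2-en-4-yn-1-ol | C#C/C(C)=C/CO | starting material
6 | [(2R,3R)-3-ethynyl-3-methyloxiran-2-yl]methanol | C#C[C@@]1(C)O[C@@H]1CO | intermediate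
7 | (2S,3R)-3-ethynyl-3-methyloxirane-2-carbaldehyde | C#C[C@@]1(C)O[C@@H]1C=O | intermediate
8 | (1S)-1-[(2R,3R)-3-ethynyl-3-methyloxiran-2-yl]prop-2-en-1-ol | C#C[C@@]1(C)O[C@@H]1[C@@H](O)C=C | intermediate
9 | 3-{(2R,3R)-3-[(1S)-1-hydroxyprop-2-en-1-yl]-2-methyloxiran-2-yl}prop-2-ynal | O=CC#C[C@@]1(C)O[C@@H]1[C@@H](O)C=C | intermediate
10 | (R)-glycidol | OC[C@@H]1CO1 | starting material
11 | (S)-2-{[(4-methoxybenzyl)oxy]methyl}oxirane | COc1ccc(COC[C@@H]2CO2)cc1 | intermediate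
12 | (R)-1-iodo-3-[(4-methoxybenzyl)oxy]propan-2-ol | COc1ccc(COC[C@@H](O)CI)cc1 | intermediate
13 | (R)-tert-butyl{[1-iodo-3-(4-methoxybenzyloxy)propan-2-yl]oxy}dimethylsilane | COc1ccc(COC[C@@H](O[Si](C)(C)C(C)(C)C)CI)cc1 | intermediate
14 | [(2R)-2-(TBSO)-3-(PMBO)propyl]triphenylphosphonium iodide | COc1ccc(COC[C@@H](O[Si](C)(C)C(C)(C)C)C[P+](c2ccccc2)(c2ccccc2)c2ccccc2)cc1.[I-] | intermediate
15 | [(2R)-2-(TBSO)-3-(PMBO)propylidene]triphenylphosphorane | COc1ccc(COC[C@@H](O[Si](C)(C)C(C)(C)C)C=P(c2ccccc2)(c2ccccc2)c2ccccc2)cc1 | intermediate (not isolated)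
16 | [(3R)-3-(TBSO)-1-methoxy-4-(PMBO)-1-oxobutan-2-yl]triphenylphosphonium chloride (both C2 epimers) | COc1ccc(COC[C@@H](O[Si](C)(C)C(C)(C)C)C([P+](c2ccccc2)(c2ccccc2)c2ccccc2)C(=O)OC)cc1.[Cl-] | intermediate (not isolated)
17 | methyl (3R)-3-(TBSO)-4-(PMBO)-2-(triphenylphosphoranylidene)butanoate | COc1ccc(COC[C@@H](O[Si](C)(C)C(C)(C)C)C(=P(c2ccccc2)(c2ccccc2)c2ccccc2)C(=O)OC)cc1 | intermediate
18 | methyl (2E)-2-[(1S)-1-(TBSO)-2-(PMBO)ethyl]-5-{(2R,3R)-3-[(1S)-1-hydroxyprop-2-en-1-yl]-2-methyloxiran-2-yl}pent-2-en-4-ynoate | COc1ccc(COC[C@@H](O[Si](C)(C)C(C)(C)C)/C(C(=O)OC)=C\C#C[C@@]2(C)O[C@@H]2[C@@H](O)C=C)cc1 | intermediate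
19 | methyl (2E,4Z)-2-[(1S)-1-(TBSO)-2-(PMBO)ethyl]-5-{(2R,3R)-3-[(1S)-1-hydroxyprop-2-en-1-yl]-2-methyloxiran-2-yl}penta-2,4-dienoate | COc1ccc(COC[C@@H](O[Si](C)(C)C(C)(C)C)/C(C(=O)OC)=C\C=C/[C@@]2(C)O[C@@H]2[C@@H](O)C=C)cc1 | intermediate
20 | methyl (2E,4Z)-5-{(2R,3R)-3-[(1S)-1-{[2-(bromomethyl)prop-2-enoyl]oxy}prop-2-en-1-yl]-2-methyloxiran-2-yl}-2-[(1S)-1-(TBSO)-2-(PMBO)ethyl]penta-2,4-dienoate | COc1ccc(COC[C@@H](O[Si](C)(C)C(C)(C)C)/C(C(=O)OC)=C\C=C/[C@@]2(C)O[C@@H]2[C@@H](OC(=O)C(=C)CBr)C=C)cc1 | intermediate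
21 | methyl (2E,4Z)-5-{(2R,3R)-3-[(2S)-4-(bromomethyl)-5-oxo-2,5-dihydrofuran-2-yl]-2-methyloxiran-2-yl}-2-[(1S)-1-(TBSO)-2-(PMBO)ethyl]penta-2,4-dienoate | COc1ccc(COC[C@@H](O[Si](C)(C)C(C)(C)C)/C(C(=O)OC)=C\C=C/[C@@]2(C)O[C@@H]2[C@H]2OC(=O)C(CBr)=C2)cc1 | intermediate
22 | methyl (2E,4Z)-5-{(2R,3R)-3-[(2S)-4-(bromomethyl)-5-oxo-2,5-dihydrofuran-2-yl]-2-methyloxiran-2-yl}-2-[(1S)-1-(TBSO)-2-hydroxyethyl]penta-2,4-dienoate | OC[C@@H](O[Si](C)(C)C(C)(C)C)/C(C(=O)OC)=C\C=C/[C@@]1(C)O[C@@H]1[C@H]1OC(=O)C(CBr)=C1 | intermediate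
23 | methyl (2E,4Z)-5-{(2R,3R)-3-[(2S)-4-(bromomethyl)-5-oxo-2,5-dihydrofuran-2-yl]-2-methyloxiran-2-yl}-2-[(1S)-1-(TBSO)-2-oxoethyl]penta-2,4-dienoate | O=C[C@@H](O[Si](C)(C)C(C)(C)C)/C(C(=O)OC)=C\C=C/[C@@]1(C)O[C@@H]1[C@H]1OC(=O)C(CBr)=C1 | intermediate
24 | allylchromium(III) dichloride of 23 (CrCl2 in place of Br on the butenolide CH2) | O=C[C@@H](O[Si](C)(C)C(C)(C)C)/C(C(=O)OC)=C\C=C/[C@@]1(C)O[C@@H]1[C@H]1OC(=O)C(C[Cr](Cl)Cl)=C1 | intermediate (not isolated)
25 | methyl (4R,5R,6S,7R,8R,9S)-9-(TBSO)-4,5-epoxy-8-hydroxygermacra-1(10)E,2Z,11(13)-trien-6,12-olid-14-oate | C=C1C(=O)O[C@H]2[C@H]1[C@@H](O)[C@@H](O[Si](C)(C)C(C)(C)C)/C(C(=O)OC)=C\C=C/[C@@]1(C)O[C@H]21 | intermediate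
26 | methyl (4R,5R,6S,7S,8S,9S)-9-(TBSO)-8-{[(2S,3S)-2,3-dimethyloxirane-2-carbonyl]oxy}-4,5-epoxygermacra-1(10)E,2Z,11(13)-trien-6,12-olid-14-oate | C=C1C(=O)O[C@H]2[C@H]1[C@H](OC(=O)[C@@]1(C)O[C@H]1C)[C@@H](O[Si](C)(C)C(C)(C)C)/C(C(=O)OC)=C\C=C/[C@@]1(C)O[C@H]21 | intermediate
27 | methyl (4R,5R,6S,7R,8S,9S)-8-{[(2S,3S)-2,3-dimethyloxirane-2-carbonyl]oxy}-4,5-epoxy-9-hydroxygermacra-1(10)E,2Z,11(13)-trien-6,12-olid-14-oate (CNP0131597.1) | C=C1C(=O)O[C@H]2[C@H]1[C@H](OC(=O)[C@@]1(C)O[C@H]1C)[C@@H](O)/C(C(=O)OC)=C\C=C/[C@@]1(C)O[C@H]21 | target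

**Step count and risks**

Total step count: 21. Longest linear sequence: 14 steps (10 → 27, steps 8–21).

Steps most likely to fail:

1. Step 19 (macrocyclic allylation). Intermolecular coupling or protonation of the allylchromium species may outrun closure of the ten-membered ring, Cr(III) salts may open the dienyl oxirane, and face selection at C7 or C8 may erode. Fallback (thermal allylboration in place of a reductive Barbier closure): 19 is esterified (DCC, DMAP) with 2-[(4,4,5,5-tetramethyl-1,3,2-dioxaborolan-2-yl)methyl]acrylic acid to give the boryl acrylate ester F1. Ring-closing metathesis (Grubbs II) gives the allylboronate butenolide F2, DDQ removes the PMB group to give the primary alcohol F3, and Dess–Martin oxidation gives the aldehyde F4. On warming in dilute toluene F4 should cyclize by intramolecular allylboration through the same chair transition state, without metal salts or reductant, and after hydrolysis of the borate the route is rejoined at 25.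

2. Step 20 (Mitsunobu inversion at C8). Displacement at the hindered ring carbinol may lose to elimination towards C7 or C9, or to acylation with retention through an acyloxyphosphonium ion. Fallback (oxidation–reduction inversion, then acylation with retention): Dess–Martin oxidation of 25 gives the C8 ketone F5. Luche reduction (NaBH4, CeCl3, MeOH, −78 °C), with hydride adding anti to the C9 silyloxy group (Felkin–Anh), should give the 8S alcohol F6. Yamaguchi esterification of F6 with 4 (2,4,6-trichlorobenzoyl chloride, Et3N, DMAP) rejoins the route at 26.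

3. Step 14 (zinc semi-reduction). Electron transfer from zinc may also cleave the propargylic C–O bond of the oxirane (allene formation), or the reduction may stall or run on. Fallback (catalytic semi-hydrogenation done before any isolated alkene is present): from 6, dianion formylation (n-BuLi, DMF, AcOH quench) gives the hydroxy ynal F7, and Wittig reaction with 17 gives the enynoate F8. Lindlar hydrogenation (Pd/CaCO3/Pb, quinoline, H2, EtOAc) gives the (2E,4Z)-dienoate F9, and Dess–Martin oxidation gives the oxirane aldehyde F10. Chelation-controlled addition of vinylmagnesium bromide, as in step 6, rejoins the route at 19.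

**Further compounds**

F1 | step 19 | methyl (2E,4Z)-2-[(1S)-1-(TBSO)-2-(PMBO)ethyl]-5-{(2R,3R)-2-methyl-3-[(1S)-1-({2-[(pinacolboryl)methyl]prop-2-enoyl}oxy)prop-2-en-1-yl]oxiran-2-yl}penta-2,4-dienoate | COc1ccc(COC[C@@H](O[Si](C)(C)C(C)(C)C)/C(C(=O)OC)=C\C=C/[C@@]2(C)O[C@@H]2[C@@H](OC(=O)C(=C)CB2OC(C)(C)C(C)(C)O2)C=C)cc1
F2 | step 19 | methyl (2E,4Z)-2-[(1S)-1-(TBSO)-2-(PMBO)ethyl]-5-{(2R,3R)-2-methyl-3-[(2S)-5-oxo-4-[(pinacolboryl)methyl]-2,5-dihydrofuran-2-yl]oxiran-2-yl}penta-2,4-dienoate | COc1ccc(COC[C@@H](O[Si](C)(C)C(C)(C)C)/C(C(=O)OC)=C\C=C/[C@@]2(C)O[C@@H]2[C@H]2OC(=O)C(CB3OC(C)(C)C(C)(C)O3)=C2)cc1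
F3 | step 19 | methyl (2E,4Z)-2-[(1S)-1-(TBSO)-2-hydroxyethyl]-5-{(2R,3R)-2-methyl-3-[(2S)-5-oxo-4-[(pinacolboryl)methyl]-2,5-dihydrofuran-2-yl]oxiran-2-yl}penta-2,4-dienoate | OC[C@@H](O[Si](C)(C)C(C)(C)C)/C(C(=O)OC)=C\C=C/[C@@]1(C)O[C@@H]1[C@H]1OC(=O)C(CB2OC(C)(C)C(C)(C)O2)=C1
F4 | step 19 | methyl (2E,4Z)-2-[(1S)-1-(TBSO)-2-oxoethyl]-5-{(2R,3R)-2-methyl-3-[(2S)-5-oxo-4-[(pinacolboryl)methyl]-2,5-dihydrofuran-2-yl]oxiran-2-yl}penta-2,4-dienoate | O=C[C@@H](O[Si](C)(C)C(C)(C)C)/C(C(=O)OC)=C\C=C/[C@@]1(C)O[C@@H]1[C@H]1OC(=O)C(CB2OC(C)(C)C(C)(C)O2)=C1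
F5 | step 20 | methyl (4R,5R,6S,7S,9S)-9-(TBSO)-4,5-epoxy-8-oxogermacra-1(10)E,2Z,11(13)-trien-6,12-olid-14-oate | C=C1C(=O)O[C@H]2[C@H]1C(=O)[C@@H](O[Si](C)(C)C(C)(C)C)/C(C(=O)OC)=C\C=C/[C@@]1(C)O[C@H]21
F6 | step 20 | methyl (4R,5R,6S,7R,8S,9S)-9-(TBSO)-4,5-epoxy-8-hydroxygermacra-1(10)E,2Z,11(13)-trien-6,12-olid-14-oate | C=C1C(=O)O[C@H]2[C@H]1[C@H](O)[C@@H](O[Si](C)(C)C(C)(C)C)/C(C(=O)OC)=C\C=C/[C@@]1(C)O[C@H]21
F7 | step 14 | 3-[(2R,3R)-3-(hydroxymethyl)-2-methyloxiran-2-yl]prop-2-ynal | O=CC#C[C@@]1(C)O[C@@H]1CO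
F8 | step 14 | methyl (2E)-2-[(1S)-1-(TBSO)-2-(PMBO)ethyl]-5-[(2R,3R)-3-(hydroxymethyl)-2-methyloxiran-2-yl]pent-2-en-4-ynoate | COc1ccc(COC[C@@H](O[Si](C)(C)C(C)(C)C)/C(C(=O)OC)=C\C#C[C@@]2(C)O[C@@H]2CO)cc1
F9 | step 14 | methyl (2E,4Z)-2-[(1S)-1-(TBSO)-2-(PMBO)ethyl]-5-[(2R,3R)-3-(hydroxymethyl)-2-methyloxiran-2-yl]penta-2,4-dienoate | COc1ccc(COC[C@@H](O[Si](C)(C)C(C)(C)C)/C(C(=O)OC)=C\C=C/[C@@]2(C)O[C@@H]2CO)cc1
F10 | step 14 | methyl (2E,4Z)-2-[(1S)-1-(TBSO)-2-(PMBO)ethyl]-5-[(2R,3S)-3-formyl-2-methyloxiran-2-yl]penta-2,4-dienoate | COc1ccc(COC[C@@H](O[Si](C)(C)C(C)(C)C)/C(C(=O)OC)=C\C=C/[C@@]2(C)O[C@@H]2C=O)cc1
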